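- I had 3 questions on 4 flasks read at 6.0 h: their order by target, and the target in the first and the last.

| flask | starting material | gas | initiator | remark | time |
|---|---|---|---|---|---|
| south-east | 11 mM | 2.3 mM (held) | 1.2 mol% | run made earlier |  |
| east | 11 mM | 2.3 mM (held) | 14 mol% | run made earlier |  |
| alpha | 11 mM | 2.3 mM (held) | 12 mol% |  | 6.0 h |
| eta | 11 mM | 2.3 mM (held) | 2 mol% |  | 6.0 h |
| zeta | 11 mM | 2.3 mM (held) | 3.2 mol% |  | 6.0 h |
| epsilon | 11 mM | 2.3 mM (held) | 0.8 mol% |  | 6.0 h |

- south-east (time / h: target / %, starting material / %): 1.33: 1.5, 97.6; 2.50: 6.3, 93.7; 4.00: 7.0, 86.7; 5.00: 7.7, 83.9; 6.00: 9.3, 78.4
- east (time / h: target / %, starting material / %): 0.500: 2.6, 97.0; 0.833: 3.1, 94.3; 1.50: 9.4, 88.6; 3.00: 14.5, 76.1; 6.00: 22.0, 52.1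

(standard deviation of a reading: 1 percentage point)

- in percentages every species weighs as the starting material in it: one ended chains A counts as two
- at the start none of coupling partner is dissolved
- the analysis behind the earlier runs scatters by 1 percentage point, standard deviation
- reactions considered so far: initiator -> 2 initiating radical; starting material + initiating radical -> capped initiator + first chain carrier; coupling partner + first chain carrier -> target + second chain carrier; starting material + second chain carrier -> by-product + first chain carrier; first chain carrier -> ended carrier; 2 first chain carrier -> ended chains A; 2 second chain carrier -> ended chains B; gas <-> coupling partner; target -> over-reaction product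

1. the flasks put in order of amount of target, in percent of the starting material charged, best first, at 6.0 h (alpha / eta / zeta / epsilon)
2. the amount of target, in percent of the starting material charged of the flask you put first, at 6.0 h
3. the amount of target, in percent of the starting material charged of the flask you put last, at 6.0 h

- My bench rule for a chain whose carriers end in pairs was that rate goes as the square root of the initiator loading.
- South-east used 21.6% of its starting material, so with a loading ratio of 11.7 the rule promised 73.8% for east, but east used 47.9%, less than that.
- I found the border by counting turnovers. Each starting material reaching target passes through one coupling partner, and I called the pool the fraction of the charge that saturation holds as coupling partner, 20.9%.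
- Dividing the starting material used by the pool, south-east had drawn 1.03 pools and east 2.29, more than south-east. No coupling partner is dissolved at the start, so passing gas feeds a flask from the first moment, and a pool only counts how many saturation loads it has delivered. The rule started from south-east's 1.03 and failed at east's 2.29, so I took about one pool as a working border, not a change of supply, and past it I stopped trusting the rule, with passing gas as a candidate rate-limiting step.
- Epsilon sat on the safe side, at 0.843 pools by the rule, and scaling south-east's target by the same root gave me 7.59%.
- Alpha sat beyond the border, so I took the short step down from east, a loading ratio of 0.857, and reckoned 20.4%. I ranked the flasks by loading.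
- The forecast gave alpha > zeta > eta > epsilon, with 21% (19% to 23%) and 7.7% (6.3% to 9%), holding that “more initiator stays better”.
- The flasks gave alpha > zeta > eta > epsilon, with 21.6% in alpha and 7.88% in epsilon.

    initiator → 2 initiating radical (k = 0.0265 h⁻¹)
    starting material + initiating radical → capped initiator + first chain carrier (k = 2.67 × 10⁵ M⁻¹ s⁻¹)
    coupling partner + first chain carrier → target + second chain carrier (k = 1.85 × 10⁵ M⁻¹ s⁻¹)
    starting material + second chain carrier → by-product + first chain carrier (k = 2.47 × 10⁵ M⁻¹ s⁻¹)
    first chain carrier → ended carrier (k = 11000 h⁻¹)
    2 first chain carrier → ended chains A (k = 7.00 × 10⁷ M⁻¹ s⁻¹)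
    2 second chain carrier → ended chains B (k = 1.10 × 10⁹ M⁻¹ s⁻¹)
    gas ⇌ coupling partner, rate k8*(csat - [coupling partner]) (kL = 0.421 h⁻¹)
    target → over-reaction product (k = 0.290 h⁻¹)

- Alpha used 2.29 pools against the 2.53 that passing gas delivers in 6.0 h to a flask held empty of coupling partner, and its coupling partner stood at 12.3% of saturation. Epsilon used 0.725 pools, with its coupling partner at 62.1% of saturation.
- For the neighbour of epsilon charged with 0.2 mol% of initiator, the root from epsilon gave 0.363 pools, below the border. Computed, that neighbour used 0.227 pools and held 2.53% target.

The data were generated by integration for substances that don't exist; the scatter is artificial.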